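**Retrosynthetic overview**

1. The target comes from hydrogenolysis of its 2,4-di-O-benzyl acid, the acid from an aldehyde (Pinnick), and the aldehyde from Vilsmeier formylation of a symmetric 5-alkylresorcinol dibenzyl ether, which breaks the ring symmetry late.
2. With H in place of the aryl group the side chain is (2R,12R)-tridecane-2,12-diol, which is C2-symmetric. Both ArCH2–C(2') and H–CH2–C(12') are therefore disconnected to (2S,12S)-1,2:12,13-diepoxytridecane. The key step differentiates its two ends in one pot: aryl nucleophile at one oxirane, hydride at the other, then acetylation in the flask.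
3. The bis-epoxide comes from heptane-1,7-diyl di-Grignard and two (S)-epichlorohydrin (two-directional; both stereocentres from one chiral-pool reagent).
4. The aryl nucleophile comes from 1,3-bis(benzyloxy)-5-bromobenzene, made from 1-bromo-3,5-difluorobenzene and benzyl alcohol by double SNAr.
5. Rings: the benzene ring is bought. The only rings made are the two oxiranes, formed together in the chain step and both opened in the key step.

Assumption: the target is taken exactly as the given SMILES, i.e. 2-[(2S,12R)-2,12-diacetoxytridecyl]-4,6-dihydroxybenzoic acid.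

**Route**

Step 1
Reactants: 1 1-bromo-3,5-difluorobenzene
Product: 2 1,3-bis(benzyloxy)-5-bromobenzene
Conditions: BnOH (2.3 equiv), NaH (2.5 equiv), NMP, 0 → 100 °C
Reagents that add atoms: benzyl alcohol, OCc1ccccc1
Why: Double SNAr (addition–elimination) in which benzyloxide displaces both fluorides, which are far better leaving groups than bromide in this mechanism and are activated inductively by the meta halogen and alkoxy substituents.

Step 2
Reactants: 3 1,7-dibromoheptane; 4 (S)-epichlorohydrin (2.2 equiv)
Product: 7 (2S,12S)-1,2:12,13-diepoxytridecane, via di-Grignard reagent 5 (not isolated), via bis-chlorohydrin 6 (not isolated)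
Conditions: Mg, THF, reflux; then 4, CuI (10 mol %), THF, −40 → 0 °C; then NaOH, MeOH/H2O, rt
Reagents that add atoms: none
Why: Two-directional copper-catalysed Grignard opening of the oxirane CH2 of 4 at both chain ends (SN2 at the unsubstituted carbon, stereocentre untouched) followed by intramolecular Williamson closure of each chlorohydrin, so both (S) centres of the C2-symmetric product are carried over unchanged from 4.

Step 3
Reactants: 2 1,3-bis(benzyloxy)-5-bromobenzene (1 equiv); 7 (2S,12S)-1,2:12,13-diepoxytridecane (2.5 equiv)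
Product: 11 (2S,12R)-1-[3,5-bis(benzyloxy)phenyl]tridecane-2,12-diyl diacetate, via aryl Grignard reagent 8 (not isolated), via epoxy alcohol 9 (not isolated), via diol 10 (not isolated)
Conditions: 2, Mg, THF, 50 °C; added slowly to 7, CuI (10 mol %), THF, −30 → 0 °C; then LiBHEt3, THF, 0 °C → rt; then Ac2O, pyridine, DMAP, 0 °C → rt
Reagents that add atoms: acetic anhydride, CC(=O)OC(C)=O
Why: Copper-catalysed aryl Grignard opening of one terminal oxirane at CH2, LiBHEt3 (Super-Hydride) opening of the other at CH2 and O-acetylation of the resulting alkoxides in the same flask; the two oxiranes of C2-symmetric 7 are homotopic, so mono-arylation gives a single compound and breaks the symmetry (excess 7 and slow addition of 8 suppress double arylation, surplus 7 ending as tridecane-2,12-diyl diacetate that is removed by chromatography), and as no bond to either stereocentre is touched the arylated end is (S) and the reduced end is (R) purely through the change of CIP ranks.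

Step 4
Reactants: 11 (2S,12R)-1-[3,5-bis(benzyloxy)phenyl]tridecane-2,12-diyl diacetate
Product: 12 (2S,12R)-1-[3,5-bis(benzyloxy)-2-formylphenyl]tridecane-2,12-diyl diacetate
Conditions: POCl3 (2 equiv), DMF, 0 → 70 °C; then aq. NaOAc, rt
Reagents that add atoms: N,N-dimethylformamide, CN(C)C=O; water, O
Why: Vilsmeier–Haack formylation in which the chloroiminium ion attacks the ring carbon that is para to one benzyloxy group, ortho to the other and next to the side chain (the two such carbons are equivalent by rotation about the aryl–CH2 bond) in preference to the more hindered carbon between the two benzyloxy groups, while acetates and benzyl ethers are inert to POCl3/DMF and to the buffered hydrolysis.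

Step 5
Reactants: 12 (2S,12R)-1-[3,5-bis(benzyloxy)-2-formylphenyl]tridecane-2,12-diyl diacetate
Product: 13 2,4-bis(benzyloxy)-6-[(2S,12R)-2,12-diacetoxytridecyl]benzoic acid
Conditions: NaClO2, NaH2PO4, 2-methyl-2-butene, t-BuOH/THF/H2O, 0 °C → rt
Reagents that add atoms: sodium chlorite, [Na+].[O-]Cl=O
Why: Pinnick (Lindgren–Kraus) oxidation converts the hindered electron-rich aldehyde into the acid while 2-methyl-2-butene scavenges HOCl, leaving acetates, benzyl ethers and both stereocentres untouched.

Step 6
Reactants: 13 2,4-bis(benzyloxy)-6-[(2S,12R)-2,12-diacetoxytridecyl]benzoic acid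
Product: 14 2-[(2S,12R)-2,12-diacetoxytridecyl]-4,6-dihydroxybenzoic acid
Conditions: H2 (1 atm), 10% Pd/C, EtOAc, rt
Reagents that add atoms: none
Why: Heterogeneous hydrogenolysis cleaves the two aryl benzyl ethers under neutral conditions, under which the non-benzylic secondary acetates, the carboxylic acid and the stereocentres are stable and lactonisation to the dihydroisocoumarin is blocked because the 2'-oxygen stays acetylated.

**Compound list**

1 | 1-bromo-3,5-difluorobenzene | Fc1cc(F)cc(Br)c1 | starting material
2 | 1,3-bis(benzyloxy)-5-bromobenzene | Brc1cc(OCc2ccccc2)cc(OCc2ccccc2)c1 | intermediate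
3 | 1,7-dibromoheptane | BrCCCCCCCBr | starting material
4 | (S)-epichlorohydrin [(2S)-2-(chloromethyl)oxirane] | ClC[C@@H]1CO1 | starting material
5 | heptane-1,7-diylbis(magnesium bromide) [di-Grignard reagent; not isolated] | Br[Mg]CCCCCCC[Mg]Br | intermediate
6 | (2S,12S)-1,13-dichlorotridecane-2,12-diol [bis-chlorohydrin; present as its magnesium alkoxide; not isolated] | ClC[C@@H](O)CCCCCCCCC[C@H](O)CCl | intermediate
7 | (2S,12S)-1,2:12,13-diepoxytridecane [(2S,2'S)-2,2'-(nonane-1,9-diyl)bis(oxirane)] | O1C[C@@H]1CCCCCCCCC[C@H]1CO1 | intermediate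
8 | [3,5-bis(benzyloxy)phenyl]magnesium bromide [not isolated] | Br[Mg]c1cc(OCc2ccccc2)cc(OCc2ccccc2)c1 | intermediate
9 | (2S)-1-[3,5-bis(benzyloxy)phenyl]-11-[(2S)-oxiran-2-yl]undecan-2-ol [present as its magnesium alkoxide; not isolated] | O[C@@H](CCCCCCCCC[C@H]1CO1)Cc1cc(OCc2ccccc2)cc(OCc2ccccc2)c1 | intermediate
10 | (2S,12R)-1-[3,5-bis(benzyloxy)phenyl]tridecane-2,12-diol [present as its dialkoxide; not isolated] | O[C@@H](CCCCCCCCC[C@@H](C)O)Cc1cc(OCc2ccccc2)cc(OCc2ccccc2)c1 | intermediate
11 | (2S,12R)-1-[3,5-bis(benzyloxy)phenyl]tridecane-2,12-diyl diacetate | CC(=O)O[C@@H](CCCCCCCCC[C@@H](C)OC(C)=O)Cc1cc(OCc2ccccc2)cc(OCc2ccccc2)c1 | intermediate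
12 | (2S,12R)-1-[3,5-bis(benzyloxy)-2-formylphenyl]tridecane-2,12-diyl diacetate | CC(=O)O[C@@H](CCCCCCCCC[C@@H](C)OC(C)=O)Cc1cc(OCc2ccccc2)cc(OCc2ccccc2)c1C=O | intermediate
13 | 2,4-bis(benzyloxy)-6-[(2S,12R)-2,12-diacetoxytridecyl]benzoic acid | CC(=O)O[C@@H](CCCCCCCCC[C@@H](C)OC(C)=O)Cc1cc(OCc2ccccc2)cc(OCc2ccccc2)c1C(=O)O | intermediate
14 | 2-[(2S,12R)-2,12-diacetoxytridecyl]-4,6-dihydroxybenzoic acid (CNP0203944.3) | CC(=O)O[C@@H](CCCCCCCCC[C@@H](C)OC(C)=O)Cc1cc(O)cc(O)c1C(=O)O | target

**Step count and risks**

Total steps: 6. Longest linear sequence: 5 (step 1 or step 2, then steps 3 to 6).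

The three steps most likely to fail:

Step 3 (statistical mono-arylation and telescoped hydride/acetylation). The fallback replaces desymmetrization of the electrophilic bis-epoxide by a three-component coupling around a nucleophilic C7 linchpin. It sets out from aryl bromide 2 through its Grignard reagent 8. CuI-catalysed opening of (R)-epichlorohydrin (ClC[C@H]1CO1) gives (2R)-1-[3,5-bis(benzyloxy)phenyl]-3-chloropropan-2-ol F1, which NaOH closes to (2R)-2-[3,5-bis(benzyloxy)benzyl]oxirane F2. F2 is added to an excess of di-Grignard reagent 5 with CuI, giving bromomagnesium (2S)-1-[3,5-bis(benzyloxy)phenyl]-10-(bromomagnesio)decan-2-olate F3, which is not isolated. Its remaining C–Mg bond is trapped in the same flask with (R)-propylene oxide (C[C@@H]1CO1) to give diol 10. Acetylation (Ac2O, pyridine, DMAP) brings it back to the route at 11.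

Step 4 (regioselectivity of formylation and reactivity of the hindered position). The fallback takes the carboxyl carbon from CO instead of DMF and sets out from 11. NBS in MeCN at 0 °C brominates para to a benzyloxy group and gives (2S,12R)-1-[3,5-bis(benzyloxy)-2-bromophenyl]tridecane-2,12-diyl diacetate F4. Alkoxycarbonylation (CO, BnOH, Et3N, Pd(OAc)2, Xantphos, toluene, 100 °C) gives benzyl 2,4-bis(benzyloxy)-6-[(2S,12R)-2,12-diacetoxytridecyl]benzoate F5. Hydrogenolysis of all three benzyl groups (H2, Pd/C, EtOAc) comes back to the route directly at target 14, skipping 12 and 13.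

Step 2 (double opening of epichlorohydrin by a di-Grignard reagent; risk of mono-addition, attack on freshly formed epoxide and erosion of ee). The fallback uses an acetylide linchpin and sets out from (S)-epichlorohydrin 4. Hepta-1,6-diyne (C#CCCCC#C) is doubly deprotonated with n-BuLi in THF at −78 °C to 1,7-dilithiohepta-1,6-diyne F6. Addition of BF3·OEt2 and then 4 opens the oxirane CH2 at both ends and gives (2S,12S)-1,13-dichlorotrideca-4,9-diyne-2,12-diol F7. Hydrogenation (H2, PtO2, EtOAc) gives bis-chlorohydrin 6, now isolated, and NaOH in MeOH closes it to 7, where it rejoins the route.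

**Further compounds**

F1 | step 3 | (2R)-1-[3,5-bis(benzyloxy)phenyl]-3-chloropropan-2-ol | ClC[C@H](O)Cc1cc(OCc2ccccc2)cc(OCc2ccccc2)c1
F2 | step 3 | (2R)-2-[3,5-bis(benzyloxy)benzyl]oxirane | O1C[C@H]1Cc1cc(OCc2ccccc2)cc(OCc2ccccc2)c1
F3 | step 3 | bromomagnesium (2S)-1-[3,5-bis(benzyloxy)phenyl]-10-(bromomagnesio)decan-2-olate | Br[Mg]CCCCCCCC[C@H](O[Mg]Br)Cc1cc(OCc2ccccc2)cc(OCc2ccccc2)c1
F4 | step 4 | (2S,12R)-1-[3,5-bis(benzyloxy)-2-bromophenyl]tridecane-2,12-diyl diacetate | CC(=O)O[C@@H](CCCCCCCCC[C@@H](C)OC(C)=O)Cc1cc(OCc2ccccc2)cc(OCc2ccccc2)c1Br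
F5 | step 4 | benzyl 2,4-bis(benzyloxy)-6-[(2S,12R)-2,12-diacetoxytridecyl]benzoate | CC(=O)O[C@@H](CCCCCCCCC[C@@H](C)OC(C)=O)Cc1cc(OCc2ccccc2)cc(OCc2ccccc2)c1C(=O)OCc1ccccc1
F6 | step 2 | 1,7-dilithiohepta-1,6-diyne | [Li]C#CCCCC#C[Li]
F7 | step 2 | (2S,12S)-1,13-dichlorotrideca-4,9-diyne-2,12-diol | ClC[C@@H](O)CC#CCCCC#CC[C@H](O)CCl
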